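## Retrosynthetic overview

1. Target 26 ⇒ C3–O ester bond by Mitsunobu inversion of the (3R)-alcohol 16 with dienoic acid 25 (from tiglic acid by asymmetric hydrogenation, Wittig and Horner–Wadsworth–Emmons olefination).
2. 16 ⇒ C3 carbinol from a ketone masked as a dimethyl ketal; C13–O by a new hydroxyl-directed allylic C–H acetoxylation; C7–O by nucleophilic epoxidation of a 7(11)-isopropylidene enone followed by epoxide-to-allylic-alcohol isomerisation.
3. Isopropylidene enone 11 ⇒ aldol with acetone and dehydration on bicyclic dienone ketal 7 ⇒ Robinson annulation of cyclohexenone 3 with methyl vinyl ketone.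
4. 3 ⇒ copper-catalysed asymmetric conjugate methylation and enolate methylation of p-benzoquinone mono(dimethyl ketal) 1.
5. Ring order: ring A is the six-membered ring of commercial 1; ring B is closed second by the Robinson annulation; no other ring is formed.

Assumption: eremophilane locants are used for the decalin (C8 enone carbonyl, C9=C10, C1=C2, C3 oxygenated, C14 on C4, C15 on C5, C11 on C7 with C12 the methylene and C13 the acetoxymethyl carbon); ligand antipodes are those that give the stated configurations; 1 is a catalogue compound.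

## Route

Step 1
Reactants: 1 4,4-dimethoxycyclohexa-2,5-dien-1-one
Product: 3 (5S,6S)-4,4-dimethoxy-5,6-dimethylcyclohex-2-en-1-one, via methylzinc enolate 2 (not isolated)
Conditions: Me2Zn (1.5 equiv), Cu(OTf)2 (2 mol %), BINOL-derived bis(1-phenylethyl)amine phosphoramidite (4 mol %), toluene, −25 °C; then MeI (10 equiv), HMPA, −25 → 0 °C
Reagents that add atoms: dimethylzinc C[Zn]C; iodomethane CI
Why: Copper-catalysed asymmetric conjugate addition (Feringa-type phosphoramidite catalysis) desymmetrises the dienone and sets C5 (the future C4) by ligand control, and the zinc enolate is C-methylated trans to the new methyl (conjugate addition–enolate alkylation); the C6 centre is set again in step 2.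

Step 2
Reactants: 3 (5S,6S)-4,4-dimethoxy-5,6-dimethylcyclohex-2-en-1-one; 4 but-3-en-2-one
Product: 7 (4aS,5S)-6,6-dimethoxy-4a,5-dimethyl-4,4a,5,6-tetrahydronaphthalen-2(3H)-one, via Michael adduct 5 (not isolated), via ketol 6 (not isolated)
Conditions: 4 (1.5 equiv), KOH (0.2 equiv), MeOH, 0 °C → rt; then KOH (1 equiv), MeOH, 60 °C
Reagents that add atoms: none
Why: Robinson annulation: C6 is the only enolisable position (C4 is a ketal carbon), the enone adds anti to the vicinal methyl so the two methyls end up cis and the quaternary centre (future C5) is set, and aldol condensation onto the ring carbonyl closes ring B as the linear dienone; an intramolecular Michael adduct would revert under the basic protic conditions, whereas the dehydration is irreversible.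

Step 3
Reactants: 7 (4aS,5S)-6,6-dimethoxy-4a,5-dimethyl-4,4a,5,6-tetrahydronaphthalen-2(3H)-one; 8 acetone
Product: 10 (4S,5S,7R)-11-hydroxy-3,3-dimethoxyeremophila-1,9-dien-8-one, via lithium enolate 9 (not isolated)
Conditions: LiN(i-Pr)2 (1.1 equiv), THF, −78 °C; 8 (3 equiv), −78 °C; AcOH quench at −78 °C
Reagents that add atoms: none
Why: Directed aldol addition of the kinetic lithium enolate: C7 is the only enolisable site (C3 is a ketal, C5 is quaternary), acetone adds anti to the angular methyl, and the C7 centre is removed again in step 4.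

Step 4
Reactants: 10 (4S,5S,7R)-11-hydroxy-3,3-dimethoxyeremophila-1,9-dien-8-one
Product: 11 (4S,5S)-3,3-dimethoxyeremophila-1,7(11),9-trien-8-one
Conditions: Burgess reagent (1.5 equiv), toluene, 60 °C
Reagents that add atoms: none
Why: Burgess dehydration (syn-elimination of the sulfamate ester toward the acidic C7–H) gives the conjugated isopropylidene enone; any isopropenyl isomer converges on the same product under the basic conditions of step 5.

Step 5
Reactants: 11 (4S,5S)-3,3-dimethoxyeremophila-1,7(11),9-trien-8-one
Product: 12 (4S,5S,7S)-7,11-epoxy-3,3-dimethoxyeremophila-1,9-dien-8-one (oxirane oxygen on the face of the two ring methyls)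
Conditions: 30% aq. H2O2, NaOH (0.5 equiv), MeOH, 0 °C → rt
Reagents that add atoms: hydrogen peroxide OO
Why: Weitz–Scheffer nucleophilic epoxidation: hydroperoxide adds to the exocyclic β-carbon C11 and the enolate closes the oxirane with the small oxygen axial on the face of the angular methyl and the bulky CMe2 group equatorial, which sets C7 as S; the ring alkenes are shielded by the fully substituted C10 and the ketal-flanked C2.

Step 6
Reactants: 12 (4S,5S,7S)-7,11-epoxy-3,3-dimethoxyeremophila-1,9-dien-8-one
Product: 13 (4S,5S,7S)-7-hydroxy-3,3-dimethoxyeremophila-1,9,11(12)-trien-8-one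
Conditions: Et2Al(TMP) (3 equiv, preformed from lithium 2,2,6,6-tetramethylpiperidide and Et2AlCl), toluene, 0 °C; aq. potassium sodium tartrate
Reagents that add atoms: none
Why: Yamamoto epoxide-to-allylic-alcohol isomerisation: the aluminium amide removes a methyl proton syn to the coordinated oxirane oxygen with cleavage of the tertiary C11–O bond (the C7–O bond α to the carbonyl stays), so C7 keeps its configuration.

Step 7
Reactants: 13 (4S,5S,7S)-7-hydroxy-3,3-dimethoxyeremophila-1,9,11(12)-trien-8-one
Product: 14 (4S,5S,7S)-13-acetoxy-7-hydroxy-3,3-dimethoxyeremophila-1,9,11(12)-trien-8-one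
Conditions: Pd(OAc)2 (10 mol %), 4,5-diazafluoren-9-one (10 mol %), benzoquinone (1.5 equiv), AcOH (5 equiv), NaOAc, 4 Å molecular sieves, dry dioxane, 45 °C
Reagents that add atoms: acetic acid CC(=O)O
Why: Proposed new method: hydroxyl-directed allylic C–H acetoxylation of a 1,1-disubstituted alkene — the tertiary C7 hydroxyl binds divalent palladium, acetate-assisted cleavage of a methyl C–H gives the only possible π-allyl (C7 is quaternary and the two allyl termini are equivalent), acetate forms the C13–O bond and benzoquinone reoxidises zerovalent palladium; the closest known reaction is the Pd(OAc)2/sulfoxide or Pd(OAc)2/diazafluorenone allylic C–H acetoxylation of monosubstituted terminal alkenes, and no stereocentre is touched.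

Step 8
Reactants: 14 (4S,5S,7S)-13-acetoxy-7-hydroxy-3,3-dimethoxyeremophila-1,9,11(12)-trien-8-one
Product: 16 (3R,4S,5S,7S)-13-acetoxy-3,7-dihydroxyeremophila-1,9,11(12)-trien-8-one, via enedione 15 (not isolated)
Conditions: 5% aq. oxalic acid, THF, 0 °C → rt; NaHCO3; then MeOH, CeCl3·7H2O, NaBH4, −78 °C
Reagents that add atoms: water O
Why: Mild ketal hydrolysis followed in the same flask by Luche reduction: hydride attacks the less hindered C3 carbonyl (C8 is flanked by the fully substituted C7) from the face opposite the axial angular methyl and gives the axial (3R) alcohol; reducing at once avoids epimerisation at C4.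

Step 9
Reactants: 17 (E)-2-methylbut-2-enoic acid (tiglic acid)
Product: 18 (R)-2-methylbutanoic acid
Conditions: H2 (100 atm), Ru(OAc)2[(R)-H8-BINAP] (0.5 mol %), MeOH, rt
Reagents that add atoms: none
Why: Noyori-type carboxylate-directed asymmetric hydrogenation sets the methyl-bearing centre (future C6′) as R by ligand control.

Step 10
Reactants: 18 (R)-2-methylbutanoic acid
Product: 19 (R)-2-methylbutan-1-ol
Conditions: LiAlH4, Et2O, 0 °C → rt
Reagents that add atoms: none
Why: Hydride reduction of the acid to the primary alcohol does not touch the stereocentre.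

Step 11
Reactants: 19 (R)-2-methylbutan-1-ol; 20 2-(triphenylphosphoranylidene)propanal
Product: 22 (2E,4R)-2,4-dimethylhex-2-enal, via (R)-2-methylbutanal 21 (not isolated)
Conditions: TEMPO (10 mol %), PhI(OAc)2 (1.05 equiv), CH2Cl2, rt; then 20, toluene, 80 °C
Reagents that add atoms: none
Why: TEMPO/PhI(OAc)2 oxidation and Wittig olefination in the same flask with the stabilised formyl ylide give the (E)-trisubstituted enal without isolating the volatile, epimerisable aldehyde.

Step 12
Reactants: 22 (2E,4R)-2,4-dimethylhex-2-enal; 23 2-(diethoxyphosphoryl)acetic acid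
Product: 25 (2E,4E,6R)-4,6-dimethylocta-2,4-dienoic acid, via phosphonate dianion 24 (not isolated)
Conditions: 23, LiN(SiMe3)2 (2.1 equiv), THF, −78 °C; then 22, −78 °C → rt; 1 M HCl
Reagents that add atoms: none
Why: Horner–Wadsworth–Emmons olefination with the dianion of the phosphonoacetic acid gives the (2E) acid directly, and the remote stereocentre is not deprotonated because the base is consumed before the enal is added.

Step 13
Reactants: 16 (3R,4S,5S,7S)-13-acetoxy-3,7-dihydroxyeremophila-1,9,11(12)-trien-8-one; 25 (2E,4E,6R)-4,6-dimethylocta-2,4-dienoic acid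
Product: 26 (3S,4S,5S,7S)-13-acetoxy-7-hydroxy-8-oxoeremophila-1,9,11(12)-trien-3-yl (2E,4E,6R)-4,6-dimethylocta-2,4-dienoate (CNP0160850.1)
Conditions: PPh3, DIAD, THF, 0 °C → rt
Reagents that add atoms: none
Why: Mitsunobu esterification forms the C3–O bond by SN2 inversion (3R to 3S) with the carboxylate entering on the open face opposite the methyls; the tertiary C7 alcohol does not react and SN2′ attack would break the dienone conjugation.

## Compound list

1 | 4,4-dimethoxycyclohexa-2,5-dien-1-one | COC1(OC)C=CC(=O)C=C1 | starting material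
2 | methylzinc (3S)-4,4-dimethoxy-3-methylcyclohexa-1,5-dien-1-olate | C[Zn]OC1=C[C@H](C)C(OC)(OC)C=C1 | intermediate
3 | (5S,6S)-4,4-dimethoxy-5,6-dimethylcyclohex-2-en-1-one | C[C@@H]1C(=O)C=CC(OC)(OC)[C@H]1C | intermediate
4 | but-3-en-2-one (methyl vinyl ketone) | CC(=O)C=C | starting material
5 | (5S,6S)-4,4-dimethoxy-5,6-dimethyl-6-(3-oxobutyl)cyclohex-2-en-1-one | CC(=O)CC[C@]1(C)C(=O)C=CC(OC)(OC)[C@H]1C | intermediate
6 | (4aS,5S)-8a-hydroxy-6,6-dimethoxy-4a,5-dimethyl-3,4,4a,5,6,8a-hexahydronaphthalen-2(1H)-one (carbinol centre not controlled) | C1C[C@]2(C)C(O)(CC1=O)C=CC(OC)(OC)[C@H]2C | intermediate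
7 | (4aS,5S)-6,6-dimethoxy-4a,5-dimethyl-4,4a,5,6-tetrahydronaphthalen-2(3H)-one | C1C[C@]2(C)C(=CC1=O)C=CC(OC)(OC)[C@H]2C | intermediate
8 | acetone | CC(C)=O | starting material
9 | lithium (4aS,5S)-6,6-dimethoxy-4a,5-dimethyl-4,4a,5,6-tetrahydronaphthalen-2-olate | [Li]OC1=CC[C@]2(C)C(=C1)C=CC(OC)(OC)[C@H]2C | intermediate
10 | (4S,5S,7R)-11-hydroxy-3,3-dimethoxyeremophila-1,9-dien-8-one | CC(C)(O)[C@H]1C[C@]2(C)C(=CC1=O)C=CC(OC)(OC)[C@H]2C | intermediate
11 | (4S,5S)-3,3-dimethoxyeremophila-1,7(11),9-trien-8-one | CC(C)=C1C[C@]2(C)C(=CC1=O)C=CC(OC)(OC)[C@H]2C | intermediate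
12 | (4S,5S,7S)-7,11-epoxy-3,3-dimethoxyeremophila-1,9-dien-8-one | CC1(C)O[C@@]12C[C@]3(C)C(=CC2=O)C=CC(OC)(OC)[C@H]3C | intermediate
13 | (4S,5S,7S)-7-hydroxy-3,3-dimethoxyeremophila-1,9,11(12)-trien-8-one | C=C(C)[C@@]1(O)C[C@]2(C)C(=CC1=O)C=CC(OC)(OC)[C@H]2C | intermediate
14 | (4S,5S,7S)-13-acetoxy-7-hydroxy-3,3-dimethoxyeremophila-1,9,11(12)-trien-8-one | C=C(COC(C)=O)[C@@]1(O)C[C@]2(C)C(=CC1=O)C=CC(OC)(OC)[C@H]2C | intermediate
15 | (4S,5S,7S)-13-acetoxy-7-hydroxyeremophila-1,9,11(12)-triene-3,8-dione | C=C(COC(C)=O)[C@@]1(O)C[C@]2(C)C(=CC1=O)C=CC(=O)[C@H]2C | intermediate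
16 | (3R,4S,5S,7S)-13-acetoxy-3,7-dihydroxyeremophila-1,9,11(12)-trien-8-one | C=C(COC(C)=O)[C@@]1(O)C[C@]2(C)C(=CC1=O)C=C[C@@H](O)[C@H]2C | intermediate
17 | (E)-2-methylbut-2-enoic acid (tiglic acid) | C/C=C(\C)C(=O)O | starting material
18 | (R)-2-methylbutanoic acid | CC[C@@H](C)C(=O)O | intermediate
19 | (R)-2-methylbutan-1-ol | CC[C@@H](C)CO | intermediate
20 | 2-(triphenylphosphoranylidene)propanal | CC(C=O)=P(c1ccccc1)(c1ccccc1)c1ccccc1 | starting material
21 | (R)-2-methylbutanal | CC[C@@H](C)C=O | intermediate
22 | (2E,4R)-2,4-dimethylhex-2-enal | CC[C@@H](C)/C=C(\C)C=O | intermediate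
23 | 2-(diethoxyphosphoryl)acetic acid | CCOP(=O)(CC(=O)O)OCC | starting material
24 | dilithium salt of the dianion of 2-(diethoxyphosphoryl)acetic acid | [Li+].[Li+].CCOP(=O)([CH-]C(=O)[O-])OCC | intermediate
25 | (2E,4E,6R)-4,6-dimethylocta-2,4-dienoic acid | CC[C@@H](C)/C=C(\C)/C=C/C(=O)O | intermediate
26 | (3S,4S,5S,7S)-13-acetoxy-7-hydroxy-8-oxoeremophila-1,9,11(12)-trien-3-yl (2E,4E,6R)-4,6-dimethylocta-2,4-dienoate | C=C(COC(C)=O)[C@@]1(O)C[C@]2(C)C(=CC1=O)C=C[C@H](OC(=O)/C=C/C(C)=C/[C@H](C)CC)[C@H]2C | target

## Step count and risks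

Total step count: 13. Longest linear sequence: 9 (steps 1–8 and 13); the acid branch is steps 9–12.

Three steps most likely to fail:

Step 7 (the proposed new C–H acetoxylation). The hindered 1,1-disubstituted alkene may react too slowly, or the tertiary palladium alkoxide may fragment. The fallback uses known chemistry and sets out from 13: catalytic SeO2 with t-BuOOH in CH2Cl2 (Sharpless allylic hydroxylation; the isopropenyl methyl is the only allylic C–H on an electron-rich alkene) gives (4S,5S,7S)-7,13-dihydroxy-3,3-dimethoxyeremophila-1,9,11(12)-trien-8-one F1. Ac2O in pyridine at 0 °C then acetylates only the primary hydroxyl, and the route is rejoined at 14.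

Step 5 (nucleophilic epoxidation). Hydroperoxide could add to the ring dienone instead of C11, or the oxirane could close on the wrong face, which would invert C7. The fallback sets out from 11 and reaches the same oxirane by an electrophilic route with double stereocontrol: NBS in aqueous acetone buffered with NaHCO3 delivers bromine to C7 on the face away from the angular methyl and water to the tertiary C11, giving (4S,5S,7R)-7-bromo-11-hydroxy-3,3-dimethoxyeremophila-1,9-dien-8-one F2. K2CO3 in MeOH then closes the oxirane with inversion at C7, so the oxygen ends on the methyl face, and the route is rejoined at 12.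

Step 8 (hydrolysis and reduction). The chelating α-ketol at C8 could be reduced in competition with C3, and the facial selectivity of a small hydride at C3 may be modest. The fallback sets out from 14, which is hydrolysed as before but with isolation of 15. The C3 carbonyl of 15 is then reduced with a ketoreductase picked from a commercial panel (NADPH recycled with glucose and glucose dehydrogenase, phosphate buffer with DMSO), so that the enzyme pocket rather than hydride sterics decides which carbonyl and which face react. An enzyme giving (3S,4S,5S,7S)-13-acetoxy-3,7-dihydroxyeremophila-1,9,11(12)-trien-8-one F3 allows esterification with 25 with retention (2,4,6-trichlorobenzoyl chloride, Et3N, DMAP; Yamaguchi), and the route is rejoined at 26 without the Mitsunobu step. A (3R)-selective enzyme rejoins at 16. Any (3S) epimer formed in the Luche reduction can be taken on in the same way.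

## Further compounds

F1 | step 7 | (4S,5S,7S)-7,13-dihydroxy-3,3-dimethoxyeremophila-1,9,11(12)-trien-8-one | C=C(CO)[C@@]1(O)C[C@]2(C)C(=CC1=O)C=CC(OC)(OC)[C@H]2C
F2 | step 5 | (4S,5S,7R)-7-bromo-11-hydroxy-3,3-dimethoxyeremophila-1,9-dien-8-one | CC(C)(O)[C@]1(Br)C[C@]2(C)C(=CC1=O)C=CC(OC)(OC)[C@H]2C
F3 | step 8 | (3S,4S,5S,7S)-13-acetoxy-3,7-dihydroxyeremophila-1,9,11(12)-trien-8-one | C=C(COC(C)=O)[C@@]1(O)C[C@]2(C)C(=CC1=O)C=C[C@H](O)[C@H]2C
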